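**Retrosynthetic overview** (PPAP numbering: C1 acyl bridgehead, C5 prenyl bridgehead, C9 bridging ketone)
1. Target 27 ⇐ O-demethylation/C3-desilylation ⇐ bridgehead (C1) lithiation–acylation of the bicyclo[3.3.1]nonenedione methyl enol ether 21. The usual malonyl annulation of a cyclohexanone and acylphloroglucinol dearomatisation are both avoided.
2. Key step: 21 ⇐ hypervalent-iodine oxidative 1,2-shift (semipinacol) ring expansion of the cis-fused hydrindanone ketol 19. The C8 quaternary carbon migrates from the carbinol carbon (which becomes C9=O) to the γ-carbon (which becomes C1).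
3. 19 ⇐ intramolecular vinylogous aldol of acylcyclopentanone 17. The C5 quaternary centre comes from C-acylation, then C-prenylation anti to the C7/C8 substituents, which places the bridge cis to the C7 prenyl group.
4. Cyclopentanone 10 ⇐ copper-catalysed asymmetric conjugate addition to 2-methylcyclopent-2-en-1-one (sets C7) and trans enolate alkylation with homoprenyl iodide (sets C8).
5. Ring order: cyclopentane (bought in 1) → methoxycyclohexenone ring (step 9) → cyclopentane expanded to the second six-membered ring (step 10).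

Assumption: the stereodescriptors of the SMILES are taken literally (C7 prenyl on the same side of the cyclohexanone ring as the C2–C3–C4 bridge and trans to the C8 homoprenyl chain), the enolised β-diketone is a freely equilibrating tautomer pair, and compounds 1, 2, 6, 11, 16 and 24 are catalogue items.

**Route**

Step 1
Reactants: 1 2-methylcyclopent-2-en-1-one; 2 4-bromo-2-methylbut-1-ene
Product: 5 (S)-trimethyl{[2-methyl-3-(3-methylbut-3-en-1-yl)cyclopent-1-en-1-yl]oxy}silane, via Grignard reagent 3 (not isolated), via magnesium enolate 4 (not isolated)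
Conditions: 2, Mg, Et2O, rt; added over 2 h to 1, CuBr·SMe2 (5 mol%), 1-[2-(diphenylphosphino)ferrocenyl]ethyldicyclohexylphosphine (Josiphos, 6 mol%; ligand enantiomer chosen for 3S), t-BuOMe, −78 °C; then Me3SiCl, Et3N, HMPA, −78 °C → rt
Reagents that add atoms: chlorotrimethylsilane C[Si](C)(C)Cl
Why: Copper-catalysed asymmetric conjugate addition of a primary alkyl Grignard reagent under chiral ferrocenyl diphosphine control sets the C3 stereocentre (future C7) as S by ligand-controlled attack on one enantioface of the enone, and silyl trapping fixes the tetrasubstituted enolate regiochemistry; the ligand hand required is to be confirmed on a test run.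

Step 2
Reactants: 6 5-bromo-2-methylpent-2-ene
Product: 7 5-iodo-2-methylpent-2-ene
Conditions: NaI, acetone, reflux
Reagents that add atoms: sodium iodide [Na+].[I-]
Why: Finkelstein halide exchange (SN2) gives the more reactive primary iodide needed to alkylate a hindered enolate.

Step 3
Reactants: 5 (S)-silyl enol ether; 7 5-iodo-2-methylpent-2-ene
Product: 9 (2R,3S)-2-methyl-3-(3-methylbut-3-en-1-yl)-2-(4-methylpent-3-en-1-yl)cyclopentan-1-one, via lithium enolate 8 (not isolated)
Conditions: MeLi, THF, 0 °C; then HMPA, 7, −78 °C → rt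
Reagents that add atoms: none
Why: Methyllithium cleaves the silyl enol ether to the regiodefined lithium enolate (regiospecific enolate generation), whose SN2 alkylation occurs on the face opposite the adjacent C3 side chain, so the new quaternary centre (future C8, 2R) carries the homoprenyl group trans to that chain.

Step 4
Reactants: 9 (2R,3S)-ketone
Product: 10 (2R,3R)-2-methyl-3-(3-methylbut-2-en-1-yl)-2-(4-methylpent-3-en-1-yl)cyclopentan-1-one
Conditions: chloro[N,N'-bis(3,5-di-tert-butylsalicylidene)-(1R,2R)-cyclohexane-1,2-diaminato]cobalt (3 mol%), PhSiH3 (6 mol%), benzene, rt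
Reagents that add atoms: none
Why: Cobalt-hydride hydrogen-atom-transfer alkene isomerisation moves the 1,1-disubstituted terminal alkene one position into the more stable trisubstituted prenyl alkene through a tertiary radical, leaving the already trisubstituted homoprenyl alkene, the ketone and both stereocentres untouched (the descriptor at C3 changes only through CIP priorities).

Step 5
Reactants: 11 methyl (E)-3-methoxybut-2-enoate
Product: 12 (E)-3-methoxybut-2-enoic acid
Conditions: KOH, MeOH/H2O, 50 °C; then 1 M HCl to pH 3, 0 °C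
Reagents that add atoms: potassium hydroxide [K+].[OH-]
Why: Ester saponification (acyl substitution by hydroxide) followed by cold, mild acidification frees the acid without hydrolysing the enol ether.

Step 6
Reactants: 12 (E)-3-methoxybut-2-enoic acid
Product: 13 (E)-3-methoxybut-2-enoyl chloride
Conditions: (COCl)2, DMF (cat.), CH2Cl2, 0 °C → rt; concentrated and used crude
Reagents that add atoms: oxalyl chloride O=C(Cl)C(Cl)=O
Why: Vilsmeier-type activation with oxalyl chloride and catalytic DMF converts the acid into the acid chloride under conditions mild enough for the enol ether.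

Step 7
Reactants: 10 (2R,3R)-ketone; 13 (E)-3-methoxybut-2-enoyl chloride
Product: 15 (2R,3S)-5-[(E)-3-methoxybut-2-enoyl]-2-methyl-3-(3-methylbut-2-en-1-yl)-2-(4-methylpent-3-en-1-yl)cyclopentan-1-one (C5 epimers equilibrating through the enol), via lithium enolate 14 (not isolated)
Conditions: LiN(SiMe3)2 (2.2 equiv), THF, −78 °C; then 13, −78 → −20 °C; AcOH quench; used without delay
Reagents that add atoms: none
Why: Crossed Claisen-type C-acylation of the only possible (C5) lithium enolate by the acid chloride, the second equivalent of base removing the acidic 1,3-dicarbonyl proton of the product so that C-acylation is driven to completion; the new C5 centre is enolisable and needs no control here.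

Step 8
Reactants: 15 acylcyclopentanone; 16 1-bromo-3-methylbut-2-ene
Product: 17 (2R,3S,5S)-5-[(E)-3-methoxybut-2-enoyl]-2-methyl-3,5-bis(3-methylbut-2-en-1-yl)-2-(4-methylpent-3-en-1-yl)cyclopentan-1-one
Conditions: K2CO3, acetone, rt
Reagents that add atoms: none
Why: SN2 C-alkylation of the soft 1,3-dicarbonyl enolate by prenyl bromide takes place on the ring face opposite the pseudo-axial C2 methyl group and the C3 prenyl group, which leaves the acyl group (future C4) cis to the C3 prenyl group and so sets the C5 quaternary centre (5S) in the relative configuration the bridge requires.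

Step 9
Reactants: 17 prenylated diketone
Product: 19 (2S,3R,3aR,7aR)-3a-hydroxy-5-methoxy-3-methyl-2,7a-bis(3-methylbut-2-en-1-yl)-3-(4-methylpent-3-en-1-yl)-1,2,3,3a,4,7a-hexahydro-7H-inden-7-one, via lithium dienolate 18 (not isolated)
Conditions: LiN(SiMe3)2 (1.2 equiv), THF, −78 → 0 °C; AcOH, −78 °C
Reagents that add atoms: none
Why: Intramolecular vinylogous aldol addition in which reversible γ-deprotonation of the β-methoxy enone gives the dienolate, whose γ-carbon can reach the ring ketone only through a six-membered transition state from the face carrying the acyl group, giving the cis-fused ketol (3aR) held as its lithium chelate until the cold quench.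

Step 10
Reactants: 19 hydrindanone ketol
Product: 21 (1S,5R,6R,7S)-4-methoxy-6-methyl-1,7-bis(3-methylbut-2-en-1-yl)-6-(4-methylpent-3-en-1-yl)bicyclo[3.3.1]non-3-ene-2,9-dione, via γ-iodane 20 (not isolated)
Conditions: KOH (5 equiv), MeOH, 0 °C; PhI(OAc)2 (1.3 equiv), 0 °C → rt
Reagents that add atoms: none
Why: Proposed new method: in KOH/MeOH the extended dienolate of the vinylogous ester is most nucleophilic at its γ-carbon C4 (activated by both the enolate and the 5-methoxy group), so attack of the trivalent iodine reagent there gives a γ-iodane whose PhI nucleofuge is displaced with inversion by the anti-periplanar, electron-rich C3–C3a bond pushed by the neighbouring tertiary alkoxide (semipinacol 1,2-shift with retention at the migrating quaternary carbon, the acyl-bearing C7a being the poorer migrating group), which expands the cyclopentane to the second six-membered ring and creates the C9 ketone and the C1 bridgehead in the only configuration the bicycle allows; the closest known reaction types are hypervalent-iodine α-functionalisation of ketone enolates and oxidative semipinacol ring expansion of α-hydroxy enolates.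

Step 11
Reactants: 21 bicyclic methyl enol ether
Product: 23 (1R,5R,6R,7S)-4-methoxy-6-methyl-1,7-bis(3-methylbut-2-en-1-yl)-6-(4-methylpent-3-en-1-yl)-3-(trimethylsilyl)bicyclo[3.3.1]non-3-ene-2,9-dione, via C3-lithio enone 22 (not isolated)
Conditions: lithium 2,2,6,6-tetramethylpiperidide (from n-BuLi and 2,2,6,6-tetramethylpiperidine, 1.3 equiv), Me3SiCl (in situ), THF, −78 °C
Reagents that add atoms: chlorotrimethylsilane C[Si](C)(C)Cl
Why: Kinetic lithiation of the accessible C3 vinylic hydrogen (α-keto vinyl anion flanked by the methoxy-bearing carbon) with in situ silyl trapping blocks C3, because the hindered bridgehead C–H next to the quaternary carbon reacts more slowly (directed lithiation–silylation).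

Step 12
Reactants: 23 C3-silylated bicycle; 24 2-methylpropanoyl chloride
Product: 26 (1R,5R,6R,7S)-4-methoxy-6-methyl-1,7-bis(3-methylbut-2-en-1-yl)-6-(4-methylpent-3-en-1-yl)-5-(2-methylpropanoyl)-3-(trimethylsilyl)bicyclo[3.3.1]non-3-ene-2,9-dione, via bridgehead lithio species 25 (not isolated)
Conditions: lithium 2,2,6,6-tetramethylpiperidide (from n-BuLi and 2,2,6,6-tetramethylpiperidine, 2 equiv), THF, −78 → −40 °C; then 24, −78 → 0 °C
Reagents that add atoms: none
Why: Bridgehead lithiation at C5 (the only remaining acidic C–H, activated by the C9 carbonyl and the neighbouring methoxy oxygen) followed by acylation of the localised carbanion installs the isobutyryl group with retention, the bicyclic frame allowing no other configuration (bridgehead carbanion acylation).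

Step 13
Reactants: 26 acylated bicycle
Product: 27 (1S,5S,7S,8R)-4-hydroxy-8-methyl-5,7-bis(3-methylbut-2-en-1-yl)-8-(4-methylpent-3-en-1-yl)-1-(2-methylpropanoyl)bicyclo[3.3.1]non-3-ene-2,9-dione (target CNP0178130.1)
Conditions: LiCl, DMSO, 120 °C; then 1 M HCl work-up
Reagents that add atoms: none
Why: Krapcho-type SN2 attack of chloride on the O-methyl group unveils the lithium β-diketonate and the C3 silyl group is lost on the acidic work-up by C-to-O silyl shift and hydrolysis (protodesilylation), giving the enolised triketone, which the target SMILES draws as one of its two rapidly equilibrating enol tautomers.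

**Compound list**

1 | 2-methylcyclopent-2-en-1-one | CC1=CCCC1=O | starting material
2 | 4-bromo-2-methylbut-1-ene | C=C(C)CCBr | starting material
3 | (3-methylbut-3-en-1-yl)magnesium bromide (not isolated) | C=C(C)CC[Mg]Br | intermediate
4 | bromomagnesium (S)-2-methyl-3-(3-methylbut-3-en-1-yl)cyclopent-1-en-1-olate (not isolated) | Br[Mg]OC1=C(C)[C@@H](CCC(C)=C)CC1 | intermediate
5 | (S)-trimethyl{[2-methyl-3-(3-methylbut-3-en-1-yl)cyclopent-1-en-1-yl]oxy}silane | C[Si](C)(C)OC1=C(C)[C@@H](CCC(C)=C)CC1 | intermediate
6 | 5-bromo-2-methylpent-2-ene | CC(C)=CCCBr | starting material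
7 | 5-iodo-2-methylpent-2-ene | CC(C)=CCCI | intermediate
8 | lithium (S)-2-methyl-3-(3-methylbut-3-en-1-yl)cyclopent-1-en-1-olate (not isolated) | [Li]OC1=C(C)[C@@H](CCC(C)=C)CC1 | intermediate
9 | (2R,3S)-2-methyl-3-(3-methylbut-3-en-1-yl)-2-(4-methylpent-3-en-1-yl)cyclopentan-1-one | O=C1[C@](C)(CCC=C(C)C)[C@@H](CCC(C)=C)CC1 | intermediate
10 | (2R,3R)-2-methyl-3-(3-methylbut-2-en-1-yl)-2-(4-methylpent-3-en-1-yl)cyclopentan-1-one | O=C1[C@](C)(CCC=C(C)C)[C@@H](CC=C(C)C)CC1 | intermediate
11 | methyl (E)-3-methoxybut-2-enoate | CO/C(C)=C/C(=O)OC | starting material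
12 | (E)-3-methoxybut-2-enoic acid | CO/C(C)=C/C(=O)O | intermediate
13 | (E)-3-methoxybut-2-enoyl chloride | CO/C(C)=C/C(Cl)=O | intermediate
14 | lithium (4S,5R)-5-methyl-4-(3-methylbut-2-en-1-yl)-5-(4-methylpent-3-en-1-yl)cyclopent-1-en-1-olate (not isolated) | [Li]OC1=CC[C@H](CC=C(C)C)[C@@]1(C)CCC=C(C)C | intermediate
15 | (2R,3S)-5-[(E)-3-methoxybut-2-enoyl]-2-methyl-3-(3-methylbut-2-en-1-yl)-2-(4-methylpent-3-en-1-yl)cyclopentan-1-one, C5 epimers/enol | CO/C(C)=C/C(=O)C1C[C@H](CC=C(C)C)[C@@](C)(CCC=C(C)C)C1=O | intermediate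
16 | 1-bromo-3-methylbut-2-ene (prenyl bromide) | CC(C)=CCBr | starting material
17 | (2R,3S,5S)-5-[(E)-3-methoxybut-2-enoyl]-2-methyl-3,5-bis(3-methylbut-2-en-1-yl)-2-(4-methylpent-3-en-1-yl)cyclopentan-1-one | CO/C(C)=C/C(=O)[C@]1(CC=C(C)C)C[C@H](CC=C(C)C)[C@@](C)(CCC=C(C)C)C1=O | intermediate
18 | lithium (E)-dienolate of 17, γ-deprotonated (not isolated) | [Li]O/C(=C/C(OC)=C)[C@]1(CC=C(C)C)C[C@H](CC=C(C)C)[C@@](C)(CCC=C(C)C)C1=O | intermediate
19 | (2S,3R,3aR,7aR)-3a-hydroxy-5-methoxy-3-methyl-2,7a-bis(3-methylbut-2-en-1-yl)-3-(4-methylpent-3-en-1-yl)-1,2,3,3a,4,7a-hexahydro-7H-inden-7-one | COC1=CC(=O)[C@]2(CC=C(C)C)C[C@H](CC=C(C)C)[C@@](C)(CCC=C(C)C)[C@]2(O)C1 | intermediate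
20 | (4R)-4-[methoxy(phenyl)-λ3-iodanyl] derivative of 19, C–I anti to the C3–C3a bond (not isolated) | COC1=CC(=O)[C@]2(CC=C(C)C)C[C@H](CC=C(C)C)[C@@](C)(CCC=C(C)C)[C@]2(O)[C@H]1I(OC)c1ccccc1 | intermediate
21 | (1S,5R,6R,7S)-4-methoxy-6-methyl-1,7-bis(3-methylbut-2-en-1-yl)-6-(4-methylpent-3-en-1-yl)bicyclo[3.3.1]non-3-ene-2,9-dione | CC(C)=CCC[C@]1(C)[C@@H](CC=C(C)C)C[C@]2(CC=C(C)C)C(=O)[C@H]1C(OC)=CC2=O | intermediate
22 | 3-lithio derivative of 21 (not isolated) | CC(C)=CCC[C@]1(C)[C@@H](CC=C(C)C)C[C@]2(CC=C(C)C)C(=O)[C@H]1C(OC)=C([Li])C2=O | intermediate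
23 | (1R,5R,6R,7S)-4-methoxy-6-methyl-1,7-bis(3-methylbut-2-en-1-yl)-6-(4-methylpent-3-en-1-yl)-3-(trimethylsilyl)bicyclo[3.3.1]non-3-ene-2,9-dione | CC(C)=CCC[C@]1(C)[C@@H](CC=C(C)C)C[C@]2(CC=C(C)C)C(=O)[C@H]1C(OC)=C([Si](C)(C)C)C2=O | intermediate
24 | 2-methylpropanoyl chloride | CC(C)C(Cl)=O | starting material
25 | 5-lithio (bridgehead) derivative of 23 (not isolated) | CC(C)=CCC[C@]1(C)[C@@H](CC=C(C)C)C[C@]2(CC=C(C)C)C(=O)[C@@]1([Li])C(OC)=C([Si](C)(C)C)C2=O | intermediate
26 | (1R,5R,6R,7S)-4-methoxy-6-methyl-1,7-bis(3-methylbut-2-en-1-yl)-6-(4-methylpent-3-en-1-yl)-5-(2-methylpropanoyl)-3-(trimethylsilyl)bicyclo[3.3.1]non-3-ene-2,9-dione | CC(C)=CCC[C@]1(C)[C@@H](CC=C(C)C)C[C@]2(CC=C(C)C)C(=O)[C@@]1(C(=O)C(C)C)C(OC)=C([Si](C)(C)C)C2=O | intermediate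
27 | (1S,5S,7S,8R)-4-hydroxy-8-methyl-5,7-bis(3-methylbut-2-en-1-yl)-8-(4-methylpent-3-en-1-yl)-1-(2-methylpropanoyl)bicyclo[3.3.1]non-3-ene-2,9-dione | CC(C)=CCC[C@]1(C)[C@@H](CC=C(C)C)C[C@]2(CC=C(C)C)C(=O)[C@@]1(C(=O)C(C)C)C(=O)C=C2O | target

**Step count and risk**

Total steps: 13. Longest linear sequence: 10 steps (1, 3, 4, 7, 8, 9, 10, 11, 12, 13, from 1 to 27). Step 2 and steps 5–6 are short side branches.

The three steps most likely to fail, most risky first:

Step 10 (ring expansion). The γ-selective attack of the iodine reagent on this regioisomeric vinylogous ester is unproven; attack at the α-carbon C6, retro-aldol opening of the congested ketol, or epoxide closure by the alkoxide could compete. The fallback sets out from 19 and comes back at 21. Me3SiOSO2CF3/Et3N (CH2Cl2, 0 °C) silylates the tertiary alcohol and enolises the vinylogous ester towards C4 to give the bis(trimethylsilyl) dienol ether F1. N-Bromosuccinimide (THF, −78 °C) brominates the electron-rich terminal carbon of that diene to give the γ-bromo enone F2. Silver trifluoromethanesulfonate (AgOSO2CF3, CH2Cl2, −40 °C) then abstracts bromide, and the same C3–C3a bond migrates with loss of the silyl group (halohydrin-type semipinacol rearrangement), giving 21.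

Step 9 (vinylogous aldol). The β-methoxy enone prefers the conformation that leads to the dienolate geometry unable to reach the ketone, and the ketol has three contiguous quaternary carbons, so retro-aldol may win under aprotic conditions. The fallback sets out from 17 and comes back at 19. 1 M HCl in THF (rt) hydrolyses the enol ether to the triketone F3. K2CO3 in MeOH (rt) then closes the ring under fully reversible, thermodynamic control (polyketide-type aldol pulled by formation of the acidic cyclic 1,3-dione) to give the hydroxy dione F4. Me2SO4/K2CO3 in acetone methylates the less hindered enol oxygen, remote from the quaternary C7a, and returns 19.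

Step 1 (asymmetric conjugate addition). α-Substituted cyclopentenones are slow, poorly selective acceptors, and every later stereocentre depends on this one. The fallback sets out from 2 (as its Grignard reagent 3) and comes back at 5. The same copper/ferrocenyl diphosphine system, using the ligand enantiomer that gives the 3S adduct, is applied to the unsubstituted, far more reactive acceptor cyclopent-2-en-1-one F5. The resulting magnesium enolate F6 is methylated (MeI, DMPU, −30 °C) to the trans ketone (2R,3S)-2-methyl-3-(3-methylbut-3-en-1-yl)cyclopentan-1-one F7. Thermodynamic silylation (Me3SiCl, NaI, Et3N, MeCN, rt) then gives the tetrasubstituted silyl enol ether 5, so the methyl group arrives as an electrophile instead of sitting on the enone.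

**Further compounds**

F1 | step 10 | 5-methoxy-3-methyl-2,7a-bis(3-methylbut-2-en-1-yl)-3-(4-methylpent-3-en-1-yl)-3a,7-bis(trimethylsilyloxy)-2,3,3a,7a-tetrahydro-1H-indene (bis-silyl dienol ether of 19) | COC=1C=C(O[Si](C)(C)C)[C@]2(CC=C(C)C)C[C@H](CC=C(C)C)[C@@](C)(CCC=C(C)C)[C@]2(O[Si](C)(C)C)C=1
F2 | step 10 | 4-bromo derivative of the 3a-O-trimethylsilyl ether of 19 (C–Br anti to the C3–C3a bond) | COC1=CC(=O)[C@]2(CC=C(C)C)C[C@H](CC=C(C)C)[C@@](C)(CCC=C(C)C)[C@]2(O[Si](C)(C)C)[C@H]1Br
F3 | step 9 | (2R,3S,5S)-2-methyl-3,5-bis(3-methylbut-2-en-1-yl)-2-(4-methylpent-3-en-1-yl)-5-(3-oxobutanoyl)cyclopentan-1-one | CC(=O)CC(=O)[C@]1(CC=C(C)C)C[C@H](CC=C(C)C)[C@@](C)(CCC=C(C)C)C1=O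
F4 | step 9 | (2S,3R,3aR,7aR)-3a-hydroxy-3-methyl-2,7a-bis(3-methylbut-2-en-1-yl)-3-(4-methylpent-3-en-1-yl)hexahydro-1H-indene-5,7-dione | O=C1CC(=O)[C@]2(CC=C(C)C)C[C@H](CC=C(C)C)[C@@](C)(CCC=C(C)C)[C@]2(O)C1
F5 | step 1 | cyclopent-2-en-1-one | O=C1C=CCC1
F6 | step 1 | bromomagnesium (S)-3-(3-methylbut-3-en-1-yl)cyclopent-1-en-1-olate | Br[Mg]OC1=C[C@@H](CCC(C)=C)CC1
F7 | step 1 | (2R,3S)-2-methyl-3-(3-methylbut-3-en-1-yl)cyclopentan-1-one | O=C1[C@H](C)[C@@H](CCC(C)=C)CC1
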